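## Retrosynthetic overview

- The C1–O ester is made last: Mitsunobu coupling of the primary alcohol with O-silylated (Z)-2-(hydroxymethyl)but-2-enoic acid (from methyl but-2-ynoate by syn-hydroalumination and hydroxymethylation), then global desilylation.
- The C1 alcohol is traced back to a C1 carboxylic acid. This exposes the enabling feature: C1(=O)–C2–CH2–CH=CH–C6H4OMe is a γ,δ-unsaturated acid, with C2 alpha to C1 and the styrene C=C in the γ,δ position.
- Key disconnection, C2–CH2 (cinnamyl): Ireland–Claisen [3,3] rearrangement of the (S)-1-(4-methoxyphenyl)allyl ester of (S)-3-(3,4-dimethoxyphenyl)-3-hydroxypropanoic acid, run as dianion, then bis-silyl ketene acetal. It joins both aryl halves, sets C2 and the E-alkene, and leaves the secondary oxygen protected.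
- The ester comes from crossed Claisen acylation of the (S)-allyl acetate with 3,4-dimethoxybenzoyl chloride, then asymmetric transfer hydrogenation (sets C3). The carbinol comes from 4-methoxybenzaldehyde, vinyl Grignard and lipase resolution.
- Rings: no ring is formed at any stage. Both benzene rings are bought; the only cyclic array is the transient six-membered chair of the key step.

Key step: step 6

Remark: the ester alkene is read as Z (methyl cis to the carboxyl), C2 as R and the carbinol carbon as S; the senses of the lipase resolution and of the transfer hydrogenation are assigned from the usual empirical models.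

## Route

Step 1
Reactants: 1 4-methoxybenzaldehyde
Product: 2 rac-1-(4-methoxyphenyl)prop-2-en-1-ol
Conditions: CH2=CHMgBr (1.2 equiv), THF, 0 °C; sat. aq NH4Cl
Reagents that add atoms: vinylmagnesium bromide, C=C[Mg]Br
Why: Grignard 1,2-addition of a vinyl nucleophile to an aromatic aldehyde gives the allylic carbinol as a racemate, which is resolved in step 2.

Step 2
Reactants: 2 rac-1-(4-methoxyphenyl)prop-2-en-1-ol
Product: 3 (S)-1-(4-methoxyphenyl)prop-2-en-1-ol
Conditions: immobilised Candida antarctica lipase B, vinyl acetate (3 equiv), MTBE, 30 °C, stopped just past half conversion; chromatography on Et3N-deactivated silica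
Reagents that add atoms: none
Why: Lipase-catalysed kinetic resolution by enantioselective transesterification: by the empirical rule for secondary alcohols (aryl large, vinyl medium) the (R)-enantiomer should be acetylated and the (S)-alcohol left, which sets the carbinol stereocentre that later steers the key step.

Step 3
Reactants: 3 (S)-1-(4-methoxyphenyl)prop-2-en-1-ol
Product: 4 (S)-1-(4-methoxyphenyl)prop-2-en-1-yl acetate
Conditions: Ac2O (1.5 equiv), Et3N (2 equiv), DMAP (5 mol %), CH2Cl2, 0 °C
Reagents that add atoms: acetic anhydride, CC(=O)OC(C)=O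
Why: DMAP-catalysed O-acetylation under basic, non-ionising conditions leaves the acid-labile p-methoxybenzylic allylic stereocentre untouched.

Step 4
Reactants: 4 (S)-1-(4-methoxyphenyl)prop-2-en-1-yl acetate; 5 3,4-dimethoxybenzoyl chloride
Product: 7 (S)-1-(4-methoxyphenyl)prop-2-en-1-yl 3-(3,4-dimethoxyphenyl)-3-oxopropanoate, via lithium ester enolate 6 (not isolated)
Conditions: LiHMDS (2.2 equiv), THF, −78 °C; 5 (1.0 equiv), −78 °C; AcOH quench at −78 °C
Reagents that add atoms: none
Why: Crossed Claisen condensation: the preformed lithium ester enolate is C-acylated by the aroyl chloride, the second equivalent of base stores the product as its unreactive β-keto ester enolate, and −78 °C keeps the allyl ester from ionising or rearranging.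

Step 5
Reactants: 7 (S)-1-(4-methoxyphenyl)prop-2-en-1-yl 3-(3,4-dimethoxyphenyl)-3-oxopropanoate
Product: 8 (S)-1-(4-methoxyphenyl)prop-2-en-1-yl (S)-3-(3,4-dimethoxyphenyl)-3-hydroxypropanoate
Conditions: RuCl[(S,S)-TsDPEN](p-cymene) (1 mol %), HCO2H/Et3N (1:1), CH2Cl2, 25 °C
Reagents that add atoms: none
Why: Asymmetric transfer hydrogenation (Noyori–Ikariya type) of the aryl ketone under catalyst control: the (S,S)-ligand should deliver hydride to the face that gives the (S)-benzylic carbinol (same sense as for acetophenone), the near-neutral formate medium should spare the allyl ester, and C=C bonds are not reduced.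

Step 6
Reactants: 8 (S)-1-(4-methoxyphenyl)prop-2-en-1-yl (S)-3-(3,4-dimethoxyphenyl)-3-hydroxypropanoate
Product: 12 (2S,4E)-2-[(S)-(3,4-dimethoxyphenyl)(triethylsilyloxy)methyl]-5-(4-methoxyphenyl)pent-4-enoic acid, via dilithium dianion 9 (not isolated), via bis-silyl ketene acetal 10 (not isolated), via triethylsilyl ester 11 (not isolated)
Conditions: LDA (2.3 equiv), THF, −78 → −40 °C; TESCl (3.5 equiv), DMPU, −78 → 23 °C; aq NaHCO3, then pH 5 citrate buffer
Reagents that add atoms: chlorotriethylsilane, CC[Si](Cl)(CC)CC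
Why: LDA converts 8 into the Li-chelated dianion 9, whose six-membered O–Li–O chelate locks the enolate with C3 cis to the enolate oxygen; double O-silylation gives ketene acetal 10, which undergoes a concerted suprafacial [3,3] shift (C2–CH2 bond formed, allylic C–O bond broken) through a chair transition state to silyl ester 11, hydrolysed on work-up. The closest known reaction type is the Ireland–Claisen rearrangement of a secondary 1-arylallyl ester, in its dianion variant for β-hydroxy esters. No ring is closed; the only cyclic array is the transient six-membered chair. The new C2 stereocentre is controlled by self-immolative 1,3-chirality transfer from the (S)-configured allylic C–O carbon: with the anisyl group pseudoequatorial and, because of the fixed ketene acetal geometry, C3 pseudoequatorial, the chair bonds the allyl terminus to the C2 face that places the new chain syn to the C3 oxygen in the backbone zigzag (2S in 12, 2R in the target), while the existing C3 centre is untouched. The step needs E-olefin geometry, linear (cinnamyl) regiochemistry and one C2 face: the pseudoequatorial anisyl group gives the E-styrene, the branched ester connectivity makes the linear product the only [3,3] outcome, and the silylated, non-chelating C3 substituent can adopt its A(1,3)-minimised rotamer (H inside, aryl anti to the forming bond) on the very face chosen by the chair, so carbinol control and C3 bias are matched. Complete silylation of the C3 alkoxide before warming is required, because the chelated dianion itself would prefer the opposite (anti) face.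

Step 7
Reactants: 12 (2S,4E)-2-[(S)-(3,4-dimethoxyphenyl)(triethylsilyloxy)methyl]-5-(4-methoxyphenyl)pent-4-enoic acid
Product: 13 (2R,4E)-2-[(S)-(3,4-dimethoxyphenyl)(triethylsilyloxy)methyl]-5-(4-methoxyphenyl)pent-4-en-1-ol
Conditions: LiAlH4 (3 equiv), THF, 0 → 23 °C; H2O, aq NaOH
Reagents that add atoms: none
Why: LiAlH4 reduction of the carboxylic acid to the primary alcohol; the carboxylate is not enolisable so C2 is safe, and the TES ether and the styrene are inert to hydride.

Step 8
Reactants: 14 methyl but-2-ynoate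
Product: 16 methyl (Z)-2-(hydroxymethyl)but-2-enoate, via vinylalane 15 (not isolated)
Conditions: DIBAL-H (1.2 equiv), NMO (1.2 equiv), THF, 0 °C; CH2O (gas, from cracked paraformaldehyde), −20 → 23 °C; aq Rochelle salt
Reagents that add atoms: formaldehyde, C=O
Why: Vinylalumination: syn-hydroalumination of the ynoate places Al at C2 and H at C3 on the same side, and C–C bond formation of the α-alumino enoate with formaldehyde then leaves CH3 cis to the ester, i.e. the Z (angelate-type) alkene.

Step 9
Reactants: 16 methyl (Z)-2-(hydroxymethyl)but-2-enoate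
Product: 17 methyl (Z)-2-[(tert-butyldimethylsilyloxy)methyl]but-2-enoate
Conditions: TBSCl (1.2 equiv), imidazole (2 equiv), CH2Cl2, 0 → 23 °C
Reagents that add atoms: tert-butyldimethylsilyl chloride, CC(C)(C)[Si](C)(C)Cl
Why: Standard silyl ether formation at the primary allylic alcohol, so that the acid can later be coupled without self-esterification.

Step 10
Reactants: 17 methyl (Z)-2-[(tert-butyldimethylsilyloxy)methyl]but-2-enoate
Product: 18 (Z)-2-[(tert-butyldimethylsilyloxy)methyl]but-2-enoic acid
Conditions: LiOH·H2O (2 equiv), THF/H2O (3:1), 0 → 23 °C; 1 M HCl to pH 4, 0 °C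
Reagents that add atoms: lithium hydroxide, [Li+].[OH-]
Why: Saponification of the methyl ester at or below room temperature, where the hindered Z-enoate should not isomerise and the TBS ether survives.

Step 11
Reactants: 13 (2R,4E)-2-[(S)-(3,4-dimethoxyphenyl)(triethylsilyloxy)methyl]-5-(4-methoxyphenyl)pent-4-en-1-ol; 18 (Z)-2-[(tert-butyldimethylsilyloxy)methyl]but-2-enoic acid
Product: 19 [(2R,4E)-2-[(S)-(3,4-dimethoxyphenyl)(triethylsilyloxy)methyl]-5-(4-methoxyphenyl)pent-4-en-1-yl] (Z)-2-[(tert-butyldimethylsilyloxy)methyl]but-2-enoate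
Conditions: PPh3 (1.3 equiv), DIAD (1.3 equiv), THF, 0 → 23 °C
Reagents that add atoms: none
Why: Mitsunobu esterification: the primary alcohol is activated as its oxyphosphonium salt and displaced by the carboxylate of 18, so the acyl group is never activated and the Z-enoate cannot isomerise by addition–elimination, the secondary oxygen is blocked as its TES ether, and no stereocentre is involved (C1 is a CH2).

Step 12
Reactants: 19 [(2R,4E)-2-[(S)-(3,4-dimethoxyphenyl)(triethylsilyloxy)methyl]-5-(4-methoxyphenyl)pent-4-en-1-yl] (Z)-2-[(tert-butyldimethylsilyloxy)methyl]but-2-enoate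
Product: 20 [(2R,4E)-2-[(S)-(3,4-dimethoxyphenyl)(hydroxy)methyl]-5-(4-methoxyphenyl)pent-4-en-1-yl] (Z)-2-(hydroxymethyl)but-2-enoate (CNP0280662.1)
Conditions: HF·pyridine, pyridine, THF, 0 → 23 °C
Reagents that add atoms: none
Why: Fluoride-mediated cleavage of both silyl ethers (TES and TBS) in pyridine-buffered HF should avoid base-induced acyl migration and acid-induced ionisation of the electron-rich benzylic carbinol.

## Compound list

1 | 4-methoxybenzaldehyde | COc1ccc(C=O)cc1 | starting material
2 | rac-1-(4-methoxyphenyl)prop-2-en-1-ol | C=CC(O)c1ccc(OC)cc1 | intermediate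
3 | (S)-1-(4-methoxyphenyl)prop-2-en-1-ol | C=C[C@H](O)c1ccc(OC)cc1 | intermediate
4 | (S)-1-(4-methoxyphenyl)prop-2-en-1-yl acetate | C=C[C@H](OC(C)=O)c1ccc(OC)cc1 | intermediate
5 | 3,4-dimethoxybenzoyl chloride | COc1ccc(C(=O)Cl)cc1OC | starting material
6 | lithium enolate of 4 | C=C[C@H](OC(=C)O[Li])c1ccc(OC)cc1 | intermediate (not isolated)
7 | (S)-1-(4-methoxyphenyl)prop-2-en-1-yl 3-(3,4-dimethoxyphenyl)-3-oxopropanoate | C=C[C@H](OC(=O)CC(=O)c1ccc(OC)c(OC)c1)c1ccc(OC)cc1 | intermediate
8 | (S)-1-(4-methoxyphenyl)prop-2-en-1-yl (S)-3-(3,4-dimethoxyphenyl)-3-hydroxypropanoate | C=C[C@H](OC(=O)C[C@H](O)c1ccc(OC)c(OC)c1)c1ccc(OC)cc1 | intermediate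
9 | dilithium dianion of 8 (C3 alkoxide and ester enolate, C3 cis to the enolate O–Li) | C=C[C@H](O/C(O[Li])=C/[C@H](O[Li])c1ccc(OC)c(OC)c1)c1ccc(OC)cc1 | intermediate (not isolated)
10 | bis(triethylsilyl) ketene acetal (C3 cis to the ketene acetal O–Si, C3–OTES) | C=C[C@H](O/C(O[Si](CC)(CC)CC)=C/[C@H](O[Si](CC)(CC)CC)c1ccc(OC)c(OC)c1)c1ccc(OC)cc1 | intermediate (not isolated)
11 | triethylsilyl (2S,4E)-2-[(S)-(3,4-dimethoxyphenyl)(triethylsilyloxy)methyl]-5-(4-methoxyphenyl)pent-4-enoate | CC[Si](CC)(CC)OC(=O)[C@@H](C/C=C/c1ccc(OC)cc1)[C@H](O[Si](CC)(CC)CC)c1ccc(OC)c(OC)c1 | intermediate (not isolated)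
12 | (2S,4E)-2-[(S)-(3,4-dimethoxyphenyl)(triethylsilyloxy)methyl]-5-(4-methoxyphenyl)pent-4-enoic acid | OC(=O)[C@@H](C/C=C/c1ccc(OC)cc1)[C@H](O[Si](CC)(CC)CC)c1ccc(OC)c(OC)c1 | intermediate
13 | (2R,4E)-2-[(S)-(3,4-dimethoxyphenyl)(triethylsilyloxy)methyl]-5-(4-methoxyphenyl)pent-4-en-1-ol | OC[C@@H](C/C=C/c1ccc(OC)cc1)[C@H](O[Si](CC)(CC)CC)c1ccc(OC)c(OC)c1 | intermediate
14 | methyl but-2-ynoate | CC#CC(=O)OC | starting material
15 | methyl (E)-2-(diisobutylalumanyl)but-2-enoate | C/C=C(/[Al](CC(C)C)CC(C)C)C(=O)OC | intermediate (not isolated)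
16 | methyl (Z)-2-(hydroxymethyl)but-2-enoate | C/C=C(/CO)C(=O)OC | intermediate
17 | methyl (Z)-2-[(tert-butyldimethylsilyloxy)methyl]but-2-enoate | C/C=C(/CO[Si](C)(C)C(C)(C)C)C(=O)OC | intermediate
18 | (Z)-2-[(tert-butyldimethylsilyloxy)methyl]but-2-enoic acid | C/C=C(/CO[Si](C)(C)C(C)(C)C)C(=O)O | intermediate
19 | [(2R,4E)-2-[(S)-(3,4-dimethoxyphenyl)(triethylsilyloxy)methyl]-5-(4-methoxyphenyl)pent-4-en-1-yl] (Z)-2-[(tert-butyldimethylsilyloxy)methyl]but-2-enoate | C/C=C(/CO[Si](C)(C)C(C)(C)C)C(=O)OC[C@@H](C/C=C/c1ccc(OC)cc1)[C@H](O[Si](CC)(CC)CC)c1ccc(OC)c(OC)c1 | intermediate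
20 | [(2R,4E)-2-[(S)-(3,4-dimethoxyphenyl)(hydroxy)methyl]-5-(4-methoxyphenyl)pent-4-en-1-yl] (Z)-2-(hydroxymethyl)but-2-enoate | C/C=C(/CO)C(=O)OC[C@@H](C/C=C/c1ccc(OC)cc1)[C@H](O)c1ccc(OC)c(OC)c1 | target

## Step count and risks

Total step count: 12. Longest linear sequence: 9 steps (steps 1–7, 11, 12); steps 8–10 form the side branch to acid 18.

Risk 1, step 6 (key step). Silylation of the C3 alkoxide may lag behind the rearrangement, so that part of the material reacts as the chelated dianion, whose facial preference opposes the chirality transfer. In addition, the p-methoxybenzylic allyl ester may ionise (loss of chirality transfer, branched product), and the β-oxygen may be eliminated from the enolate. The fallback uses only known chemistry and sets the two centres by an aldol reaction instead. It sets out from racemic carbinol 2, whose stereocentre is irrelevant here. Johnson–Claisen rearrangement with triethyl orthoacetate (cat. propionic acid, 130 °C) should give ethyl (E)-5-(4-methoxyphenyl)pent-4-enoate F1. Saponification gives (E)-5-(4-methoxyphenyl)pent-4-enoic acid F2. Its pivaloyl mixed anhydride acylates lithiated (S)-4-benzyloxazolidin-2-one to give (S)-4-benzyl-3-[(E)-5-(4-methoxyphenyl)pent-4-enoyl]oxazolidin-2-one F3. Evans syn-aldol reaction (Bu2BOTf, iPr2NEt, commercial 3,4-dimethoxybenzaldehyde, −78 → 0 °C) should give (S)-4-benzyl-3-[(2S,4E)-2-[(S)-(3,4-dimethoxyphenyl)(hydroxy)methyl]-5-(4-methoxyphenyl)pent-4-enoyl]oxazolidin-2-one F4. Silylation (TESOTf, 2,6-lutidine) gives its triethylsilyl ether F5, and LiBH4 reduction removes the auxiliary. The fallback comes back to the route at alcohol 13.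

Risk 2, step 5. The acid-labile allyl ester may ionise or undergo 1,3-transposition in the formate medium, the ruthenium catalyst may cleave the allyl ester, and the remote stereocentre may lower the selectivity of hydride delivery. The fallback sets C3 before the labile ester exists. It sets out from acid chloride 5. Acylation of potassium ethyl malonate (MgCl2, Et3N, MeCN) with decarboxylation gives ethyl 3-(3,4-dimethoxyphenyl)-3-oxopropanoate F6. Transfer hydrogenation with the same (S,S)-catalyst in the usual 5:2 HCO2H/Et3N mixture gives ethyl (S)-3-(3,4-dimethoxyphenyl)-3-hydroxypropanoate F7. TBSCl/imidazole gives ethyl (S)-3-[(tert-butyldimethylsilyl)oxy]-3-(3,4-dimethoxyphenyl)propanoate F8, and LiOH gives (S)-3-[(tert-butyldimethylsilyl)oxy]-3-(3,4-dimethoxyphenyl)propanoic acid F9. Carbodiimide esterification (EDC, DMAP, 0 °C) with carbinol 3 gives (S)-1-(4-methoxyphenyl)prop-2-en-1-yl (S)-3-[(tert-butyldimethylsilyl)oxy]-3-(3,4-dimethoxyphenyl)propanoate F10. Desilylation with AcOH-buffered TBAF comes back to the route at hydroxy ester 8.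

Risk 3, step 8. The α-alumino enoate may equilibrate through its allenolate and lose the Z geometry, the ester may be over-reduced by the hydride, and capture of gaseous formaldehyde may be inefficient. The fallback replaces the aluminium chemistry by tin and palladium. It sets out from ynoate 14. Pd(PPh3)4-catalysed syn-hydrostannation with Bu3SnH gives methyl (E)-2-(tributylstannyl)but-2-enoate F11. Iododestannylation (I2, CH2Cl2, 0 °C) with retention gives methyl (E)-2-iodobut-2-enoate F12. Stille coupling with (tributylstannyl)methanol (Pd(PPh3)4, CuI, DMF) installs the hydroxymethyl group with retention and comes back to the route at ester 16.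

## Further compounds

F1 | step 6 | ethyl (E)-5-(4-methoxyphenyl)pent-4-enoate | CCOC(=O)CC/C=C/c1ccc(OC)cc1
F2 | step 6 | (E)-5-(4-methoxyphenyl)pent-4-enoic acid | OC(=O)CC/C=C/c1ccc(OC)cc1
F3 | step 6 | (S)-4-benzyl-3-[(E)-5-(4-methoxyphenyl)pent-4-enoyl]oxazolidin-2-one | O=C(CC/C=C/c1ccc(OC)cc1)N1[C@@H](Cc2ccccc2)COC1=O
F4 | step 6 | (S)-4-benzyl-3-[(2S,4E)-2-[(S)-(3,4-dimethoxyphenyl)(hydroxy)methyl]-5-(4-methoxyphenyl)pent-4-enoyl]oxazolidin-2-one | O=C([C@@H](C/C=C/c1ccc(OC)cc1)[C@H](O)c1ccc(OC)c(OC)c1)N1[C@@H](Cc2ccccc2)COC1=O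
F5 | step 6 | (S)-4-benzyl-3-[(2S,4E)-2-[(S)-(3,4-dimethoxyphenyl)(triethylsilyloxy)methyl]-5-(4-methoxyphenyl)pent-4-enoyl]oxazolidin-2-one | O=C([C@@H](C/C=C/c1ccc(OC)cc1)[C@H](O[Si](CC)(CC)CC)c1ccc(OC)c(OC)c1)N1[C@@H](Cc2ccccc2)COC1=O
F6 | step 5 | ethyl 3-(3,4-dimethoxyphenyl)-3-oxopropanoate | CCOC(=O)CC(=O)c1ccc(OC)c(OC)c1
F7 | step 5 | ethyl (S)-3-(3,4-dimethoxyphenyl)-3-hydroxypropanoate | CCOC(=O)C[C@H](O)c1ccc(OC)c(OC)c1
F8 | step 5 | ethyl (S)-3-[(tert-butyldimethylsilyl)oxy]-3-(3,4-dimethoxyphenyl)propanoate | CCOC(=O)C[C@H](O[Si](C)(C)C(C)(C)C)c1ccc(OC)c(OC)c1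
F9 | step 5 | (S)-3-[(tert-butyldimethylsilyl)oxy]-3-(3,4-dimethoxyphenyl)propanoic acid | OC(=O)C[C@H](O[Si](C)(C)C(C)(C)C)c1ccc(OC)c(OC)c1
F10 | step 5 | (S)-1-(4-methoxyphenyl)prop-2-en-1-yl (S)-3-[(tert-butyldimethylsilyl)oxy]-3-(3,4-dimethoxyphenyl)propanoate | C=C[C@H](OC(=O)C[C@H](O[Si](C)(C)C(C)(C)C)c1ccc(OC)c(OC)c1)c1ccc(OC)cc1
F11 | step 8 | methyl (E)-2-(tributylstannyl)but-2-enoate | C/C=C(/[Sn](CCCC)(CCCC)CCCC)C(=O)OC
F12 | step 8 | methyl (E)-2-iodobut-2-enoate | C/C=C(/I)C(=O)OC
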